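All runs were generated by integration for substances that don't exist, and the scatter is random.

0.286 was the number I carried to these flasks. It counts the parts of E made per part of D lost any other way, for each equivalent of L charged. I called it the split, a selectivity factor.

the same everywhere: D 0.12 M; Q 19 mM (held)
- alder: L 0.15 M; temperature 2 °C; run made earlier
- oak: L 0.22 M; temperature 19 °C; run made earlier
- theta: L 0.300 M; temperature −5 °C; time 80 min
- zeta: L 0.300 M; temperature 25 °C; time 80 min

- alder (time / min: E / %, D / %): 4.00: 0.5, 99.8; 12.0: 1.2, 97.2; 25.0: 1.0, 95.6; 30.0: 0.9, 93.5; 50.0: 1.3, 90.5; 60.0: 3.7, 87.5; 80.0: 4.1, 83.0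
- oak (time / min: E / %, D / %): 4.00: 2.8, 91.1; 8.00: 5.1, 82.0; 10.0: 5.8, 74.5; 15.0: 11.8, 65.7; 20.0: 16.5, 58.5; 25.0: 14.1, 52.4

(readings scatter by 1 percentage point)

- at the start none of Q is in solution

1. the best flask by amount of E, in percent of the D charged; "all alike" if 1.5 percentage points covers them all (theta / zeta / all alike)
2. amount of E at the end, in percent of the D charged, theta
3. amount of E at the end, in percent of the D charged, zeta

I pooled the last two readings of each run. Alder, at 2 °C, gave 0.288. Oak, at 19 °C, gave 0.285. They matched, though each E reading carries 1 percentage point. So I tied the split to L and set temperature aside.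

I took the loss of D as first order and free of L. That gave 0.00233 min⁻¹ in alder and 0.0259 min⁻¹ in oak, so an activation energy of 94.6 kJ mol⁻¹. For zeta that meant 0.0566 min⁻¹.

I drew zeta's curve. With 2.50 equivalents of L, E took a share of 0.417 of the D lost, so it rose at first by 0.0236 min⁻¹ of the charge. I put the knee near the half-life of D, 12.2 min. For 80 min I reckoned D in zeta at 1.08%. L fell as E formed, so I used a mean amount of L, and I reckoned E in zeta levelling at 39.2%. For theta, with the same share, I reckoned a loss of 6.13% of its D and 2.56% of E.

The forecast named zeta best, with 2.5% in theta and 32% in zeta, holding that “Selectivity seems to rise with temperature”. There we parted: I put that rise down to L.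

Zeta gave 40.3% of E and theta 2.21%, so zeta was best, 8.3 points above the forecast. Beside the E in zeta stood 58.7% of the other product Z. Taken over the 2.30 equivalents of L present on average, E over Z came to 0.298, where the readings had given a split of 0.286.

    D → X (k = 9.70 × 10⁻⁴ s⁻¹, Ea = 95.0 kJ mol⁻¹)
    L + X → E (k = 0.330 L mol⁻¹ s⁻¹, Ea = 45.0 kJ mol⁻¹)
    G + X → Z (k = 7.10 L mol⁻¹ s⁻¹, Ea = 39.0 kJ mol⁻¹)
    G → J (k = 7.00 × 10⁻⁶ s⁻¹, Ea = 108 kJ mol⁻¹)
    Q ⇌ G, rate k5*(csat - [G]) (kL = 0.120 s⁻¹)
    (constants at 25 °C)

The neighbour flask was zeta with 0.18 M of L, or 1.50 equiv. In that flask the split gave a first share of 0.301, and with a mean amount of L, a reckoned E of 27.6%. The computed flask gave 28.6%.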